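**Retrosynthetic overview**

- Last bond made between the two halves: the exocyclic =CH– carbon (C1′) to the methyl-bearing stereocentre (C2′), by a stereoretentive Pd-catalysed sp2–sp3 Negishi coupling of an (E)-5-(iodomethylene) tetronate with a configurationally defined secondary alkylzinc. This one operation joins the finished heterocycle to the complete C20 side chain and transfers both stereo-elements, so only one deprotection follows.
- Enabling feature: the enol-lactone double bond C5=C1′ exocyclic to the furan-2(5H)-one ring, with ring oxygen O1 and C2′ trans. This is the anti-addition pattern of a carboxylate oxygen and a carbon across a terminal alkyne, so C1′ is available as an E C–I bond by 5-exo-dig iodolactonisation of a cis-enynoic acid. C2′ (H, CH3, CH2R) is a plain secondary carbon available as C–I/C–Zn from (R)-propylene oxide.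
- Side chain: the skipped E,E-diene comes from Zr-catalysed methylalumination of (R)-hept-6-yn-2-ol and Pd-catalysed allylation with an allylic acetate made from geranyl acetate and 3-bromofuran (ketone masked as a dioxolane).
- Rings: the furan is bought; the dioxolane is a temporary ring; the butenolide ring of 3-methyltetronic acid is opened to the enynoic acid and closed again with E geometry before the key step; no ring is formed afterwards.

Key step: step 14

Remark: the exocyclic double bond of the target is read as 5E (side chain cis to the C4 oxygen, trans to O1), the less stable geometry, and C2′ as S. 3-Methyltetronic acid and (4-bromobut-1-yn-1-yl)trimethylsilane are taken as purchasable.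

**Route**

Step 1
Reactants: 1 3-methyltetronic acid
Product: 2 4-(methoxymethoxy)-3-methylfuran-2(5H)-one
Conditions: MOMCl, i-Pr2NEt, CH2Cl2, 0 °C → rt
Reagents that add atoms: chloromethyl methyl ether, COCCl
Why: O-alkylation of the vinylogous acid at the 4-oxygen with the hard α-chloro ether (Williamson-type acetal formation) should give a vinylogous-ester acetal that withstands amide bases, iodine and organozinc reagents and is shed by dilute acid in the last step.

Step 2
Reactants: 2 4-(methoxymethoxy)-3-methylfuran-2(5H)-one
Product: 4 5-hydroxy-4-(methoxymethoxy)-3-methylfuran-2(5H)-one (racemic), via sodium furanolate 3 (not isolated)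
Conditions: NaHMDS, THF, −78 °C; then 2-(phenylsulfonyl)-3-phenyloxaziridine, −78 °C; AcOH
Reagents that add atoms: 2-(phenylsulfonyl)-3-phenyloxaziridine, O=S(=O)(c1ccccc1)N1OC1c1ccccc1
Why: Deprotonation at C5 gives the aromatic 2-oxidofuran, which should take up electrophilic oxygen at C5 (enolate hydroxylation); the new C5 centre is racemic and without consequence because it becomes an sp carbon in step 3.

Step 3
Reactants: 4 5-hydroxy-4-(methoxymethoxy)-3-methylfuran-2(5H)-one
Product: 6 (2E)-3-(methoxymethoxy)-2-methylpent-2-en-4-ynoic acid, via lithium formylacrylate 5 (not isolated)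
Conditions: TMSCHN2, n-BuLi (2.3 equiv), THF, −78 → 0 °C; then cold 0.5 M HCl to pH 3
Reagents that add atoms: (trimethylsilyl)diazomethane, C[Si](C)(C)C=[N+]=[N-]
Why: Base opens the lactol (pseudo-acid) to the carboxylate aldehyde 5, and the Colvin variant of the Seyferth–Gilbert homologation (addition, Peterson elimination, loss of N2, 1,2-H shift of the alkylidene carbene) should turn CHO into C≡CH, so the cis relation of carboxyl and alkyne is inherited from the ring.

Step 4
Reactants: 6 (2E)-3-(methoxymethoxy)-2-methylpent-2-en-4-ynoic acid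
Product: 7 (5E)-5-(iodomethylene)-4-(methoxymethoxy)-3-methylfuran-2(5H)-one
Conditions: I2, NaHCO3, MeCN, 0 °C → rt, dark
Reagents that add atoms: iodine, II
Why: Iodolactonisation adds the carboxylate oxygen and iodine anti across the terminal alkyne in the 5-exo-dig mode (attack at the internal alkyne carbon rather than 6-endo closure), which should place iodine trans to the ring oxygen and fix the E geometry.

Step 5
Reactants: 8 geranyl acetate
Product: 9 (2E)-5-(3,3-dimethyloxiran-2-yl)-3-methylpent-2-en-1-yl acetate (racemic)
Conditions: mCPBA, NaHCO3, CH2Cl2, 0 °C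
Reagents that add atoms: 3-chloroperoxybenzoic acid, OOC(=O)c1cccc(Cl)c1
Why: Prilezhaev epoxidation should pick the electron-rich 6,7-double bond over the 2,3-double bond, which is deactivated by the allylic acetate; the racemic epoxide is cleaved in step 6.

Step 6
Reactants: 9 (2E)-5-(3,3-dimethyloxiran-2-yl)-3-methylpent-2-en-1-yl acetate
Product: 10 (2E)-3-methyl-6-oxohex-2-en-1-yl acetate
Conditions: H5IO6, THF/H2O, 0 °C → rt
Reagents that add atoms: none
Why: Periodic acid hydrolyses the epoxide to the glycol and cleaves it in the same flask (glycol cleavage), leaving the E trisubstituted alkene and the allylic acetate untouched.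

Step 7
Reactants: 11 3-bromofuran; 10 (2E)-3-methyl-6-oxohex-2-en-1-yl acetate
Product: 13 (2E)-6-(furan-3-yl)-6-hydroxy-3-methylhex-2-en-1-yl acetate (racemic), via 3-furyllithium 12 (not isolated)
Conditions: 11, n-BuLi, THF, −78 °C; slow addition to 10, −78 °C; AcOH
Reagents that add atoms: none
Why: Bromine–lithium exchange below −70 °C gives 3-furyllithium without migration to C2, and 1,2-addition to the aldehyde at −78 °C should outrun attack on the acetate; the racemic carbinol centre is oxidised in step 8.

Step 8
Reactants: 13 (2E)-6-(furan-3-yl)-6-hydroxy-3-methylhex-2-en-1-yl acetate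
Product: 14 (2E)-6-(furan-3-yl)-3-methyl-6-oxohex-2-en-1-yl acetate
Conditions: activated MnO2, CH2Cl2, rt
Reagents that add atoms: none
Why: Activated MnO2 oxidises the furylic (benzylic-type) alcohol selectively to the aryl ketone without touching the allylic acetate or the alkene.

Step 9
Reactants: 14 (2E)-6-(furan-3-yl)-3-methyl-6-oxohex-2-en-1-yl acetate
Product: 15 (2E)-5-[2-(furan-3-yl)-1,3-dioxolan-2-yl]-3-methylpent-2-en-1-yl acetate
Conditions: (TMSOCH2)2, TMSOTf (cat.), CH2Cl2, −78 → −20 °C; pyridine
Reagents that add atoms: 1,2-bis(trimethylsilyloxy)ethane, C[Si](C)(C)OCCO[Si](C)(C)C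
Why: Noyori ketalisation is driven by formation of the Si–O–Si bond at low temperature and should mask the ketone against t-BuLi without acid strong enough to ionise the allylic acetate or harm the furan.

Step 10
Reactants: 16 (4-bromobut-1-yn-1-yl)trimethylsilane; 17 (R)-propylene oxide
Product: 19 (2R)-7-(trimethylsilyl)hept-6-yn-2-ol, via Grignard reagent 18 (not isolated)
Conditions: 16, Mg, THF; then 17, CuI (cat.), −30 → 0 °C; aq. NH4Cl
Reagents that add atoms: none
Why: The Grignard reagent opens the epoxide under copper catalysis at the unsubstituted carbon (SN2), so the C–O stereocentre of 17 is carried over unchanged as the R carbinol.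

Step 11
Reactants: 19 (2R)-7-(trimethylsilyl)hept-6-yn-2-ol
Product: 20 (2R)-hept-6-yn-2-ol
Conditions: K2CO3 (cat.), MeOH, rt
Reagents that add atoms: none
Why: Methanolysis of the alkynyl C–Si bond (protodesilylation) frees the terminal alkyne; the carbinol centre is not involved.

Step 12
Reactants: 20 (2R)-hept-6-yn-2-ol; 15 (2E)-5-[2-(furan-3-yl)-1,3-dioxolan-2-yl]-3-methylpent-2-en-1-yl acetate
Product: 22 (2R,6E,9E)-12-[2-(furan-3-yl)-1,3-dioxolan-2-yl]-6,10-dimethyldodeca-6,9-dien-2-ol, via alkenylalane 21 (not isolated)
Conditions: Me3Al (3 equiv), Cp2ZrCl2 (cat.), CH2Cl2, 0 °C → rt; volatiles removed in vacuo; then 15, Pd(PPh3)4 (cat.), THF, rt; Rochelle salt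
Reagents that add atoms: trimethylaluminium, C[Al](C)C
Why: Zirconium-catalysed methylalumination (Negishi carboalumination) adds CH3 and Al syn with Al at the terminal carbon, which fixes the 6E alkene, and the Pd-catalysed alkenyl–allyl coupling should attack the less hindered terminus of the π-allyl complex with retention of both geometries to give the skipped E,E-diene, the dioxolane being spared because excess Me3Al is pumped off and THF damps the Lewis acidity.

Step 13
Reactants: 22 (2R,6E,9E)-12-[2-(furan-3-yl)-1,3-dioxolan-2-yl]-6,10-dimethyldodeca-6,9-dien-2-ol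
Product: 23 2-(furan-3-yl)-2-[(3E,6E,11S)-11-iodo-3,7-dimethyldodeca-3,6-dien-1-yl]-1,3-dioxolane
Conditions: PPh3, I2, imidazole, CH2Cl2, −10 → 0 °C (Ph3P·I2 preformed)
Reagents that add atoms: iodine, II
Why: Appel iodination through the alkoxyphosphonium ion is an SN2 displacement by iodide, so the R carbinol should give the S iodide with inversion, low temperature and short contact limiting erosion by iodide exchange.

Step 14
Reactants: 23 2-(furan-3-yl)-2-[(3E,6E,11S)-11-iodo-3,7-dimethyldodeca-3,6-dien-1-yl]-1,3-dioxolane; 7 (5E)-5-(iodomethylene)-4-(methoxymethoxy)-3-methylfuran-2(5H)-one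
Product: 26 (5E)-5-[(2S,6E,9E)-12-[2-(furan-3-yl)-1,3-dioxolan-2-yl]-2,6,10-trimethyldodeca-6,9-dien-1-ylidene]-4-(methoxymethoxy)-3-methylfuran-2(5H)-one, via alkyllithium 24 (not isolated), via alkylzinc 25 (not isolated)
Conditions: t-BuLi (2.2 equiv), pentane/Et2O 3:2, −100 °C, inverse addition; Me3SiCH2ZnBr·LiBr, THF, −100 → −30 °C; then 7, [Pd(μ-I)(P t-Bu3)]2 (cat.), toluene, −25 °C; aq. NH4Cl
Reagents that add atoms: none
Why: Iodine–lithium exchange at −100 °C in a non-polar medium is faster than inversion of the unstabilised secondary carbanion and should give 24 with retention, and immediate transfer to zinc (retention) gives the mixed dialkylzinc 25, which is configurationally stable and carries the non-transferable Me3SiCH2 group. Pd(0)/P(t-Bu)3 inserts into the C(sp2)–I bond of 7 with retention of the alkene geometry, the secondary alkyl group is transferred from zinc with retention, and fast reductive elimination from the bulky monophosphine complex should outrun β-hydride elimination and chain walking; the closest known reaction type is the stereoretentive Negishi coupling of chiral non-stabilised secondary alkylzinc reagents with alkenyl iodides. No ring is closed in this step. No stereocentre is created: C2′ (S) is relayed from the epoxide carbon of 17 through one inversion (step 13) and three retentive events, and the 5E geometry is relayed from the anti iodolactonisation of step 4. The step needs retention at C2′ (secured by the low temperature, the non-polar medium and the immediate Li→Zn transfer), retention of the less stable E alkene (secured by stereospecific oxidative addition and reductive elimination at −25 °C, through the same kind of vinyl-palladium species that gives E products in oxypalladation–coupling of alkynoic acids), and chemoselectivity for C–I over the lactone and the MOM acetal (secured by the mild organozinc).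

Step 15
Reactants: 26 (5E)-5-[(2S,6E,9E)-12-[2-(furan-3-yl)-1,3-dioxolan-2-yl]-2,6,10-trimethyldodeca-6,9-dien-1-ylidene]-4-(methoxymethoxy)-3-methylfuran-2(5H)-one
Product: 27 (5E)-5-[(2S,6E,9E)-13-(furan-3-yl)-2,6,10-trimethyl-13-oxotrideca-6,9-dien-1-ylidene]-4-hydroxy-3-methylfuran-2(5H)-one
Conditions: TsOH·H2O (cat.), acetone/H2O 9:1, rt, dark
Reagents that add atoms: water, O
Why: Dilute non-nucleophilic acid should hydrolyse the dioxolane (through the furyl-stabilised oxocarbenium ion) and the vinylogous-ester MOM acetal (the tetronate is a good leaving group) in one operation, leaving the stereocentre and the E enol-lactone double bond untouched.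

**Compound list**

1 | 3-methyltetronic acid (4-hydroxy-3-methylfuran-2(5H)-one) | CC1=C(O)COC1=O | starting material
2 | 4-(methoxymethoxy)-3-methylfuran-2(5H)-one | CC1=C(OCOC)COC1=O | intermediate
3 | sodium 4-(methoxymethoxy)-3-methylfuran-2-olate (not isolated) | CC1=C([O-])OC=C1OCOC.[Na+] | intermediate
4 | 5-hydroxy-4-(methoxymethoxy)-3-methylfuran-2(5H)-one (racemic) | CC1=C(OCOC)C(O)OC1=O | intermediate
5 | lithium (2E)-3-(methoxymethoxy)-2-methyl-4-oxobut-2-enoate (not isolated; carboxylate and formyl cis) | O=C/C(OCOC)=C(/C)C(=O)[O-].[Li+] | intermediate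
6 | (2E)-3-(methoxymethoxy)-2-methylpent-2-en-4-ynoic acid (carboxyl and ethynyl cis) | C#C/C(OCOC)=C(/C)C(=O)O | intermediate
7 | (5E)-5-(iodomethylene)-4-(methoxymethoxy)-3-methylfuran-2(5H)-one | CC1=C(OCOC)/C(=C\I)OC1=O | intermediate
8 | geranyl acetate | CC(=O)OC/C=C(\C)CCC=C(C)C | starting material
9 | (2E)-5-(3,3-dimethyloxiran-2-yl)-3-methylpent-2-en-1-yl acetate (racemic) | CC(=O)OC/C=C(\C)CCC1OC1(C)C | intermediate
10 | (2E)-3-methyl-6-oxohex-2-en-1-yl acetate | CC(=O)OC/C=C(\C)CCC=O | intermediate
11 | 3-bromofuran | Brc1ccoc1 | starting material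
12 | 3-furyllithium (not isolated) | [Li]c1ccoc1 | intermediate
13 | (2E)-6-(furan-3-yl)-6-hydroxy-3-methylhex-2-en-1-yl acetate (racemic) | CC(=O)OC/C=C(\C)CCC(O)c1ccoc1 | intermediate
14 | (2E)-6-(furan-3-yl)-3-methyl-6-oxohex-2-en-1-yl acetate | CC(=O)OC/C=C(\C)CCC(=O)c1ccoc1 | intermediate
15 | (2E)-5-[2-(furan-3-yl)-1,3-dioxolan-2-yl]-3-methylpent-2-en-1-yl acetate | CC(=O)OC/C=C(\C)CCC1(OCCO1)c1ccoc1 | intermediate
16 | (4-bromobut-1-yn-1-yl)trimethylsilane | C[Si](C)(C)C#CCCBr | starting material
17 | (R)-propylene oxide | C[C@@H]1CO1 | starting material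
18 | [4-(trimethylsilyl)but-3-yn-1-yl]magnesium bromide (not isolated) | C[Si](C)(C)C#CCC[Mg]Br | intermediate
19 | (2R)-7-(trimethylsilyl)hept-6-yn-2-ol | C[C@@H](O)CCCC#C[Si](C)(C)C | intermediate
20 | (2R)-hept-6-yn-2-ol | C[C@@H](O)CCCC#C | intermediate
21 | dimethylaluminium (2R,6E)-7-(dimethylalumanyl)-6-methylhept-6-en-2-olate (not isolated) | C[C@@H](O[Al](C)C)CCC/C(C)=C/[Al](C)C | intermediate
22 | (2R,6E,9E)-12-[2-(furan-3-yl)-1,3-dioxolan-2-yl]-6,10-dimethyldodeca-6,9-dien-2-ol | C[C@@H](O)CCC/C(C)=C/C/C=C(\C)CCC1(OCCO1)c1ccoc1 | intermediate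
23 | 2-(furan-3-yl)-2-[(3E,6E,11S)-11-iodo-3,7-dimethyldodeca-3,6-dien-1-yl]-1,3-dioxolane | C[C@H](I)CCC/C(C)=C/C/C=C(\C)CCC1(OCCO1)c1ccoc1 | intermediate
24 | secondary alkyllithium from 23, C–Li in place of C–I with retained configuration (not isolated) | C[C@H]([Li])CCC/C(C)=C/C/C=C(\C)CCC1(OCCO1)c1ccoc1 | intermediate
25 | secondary alkyl[(trimethylsilyl)methyl]zinc from 24, configuration retained (not isolated) | C[C@H]([Zn]C[Si](C)(C)C)CCC/C(C)=C/C/C=C(\C)CCC1(OCCO1)c1ccoc1 | intermediate
26 | (5E)-5-[(2S,6E,9E)-12-[2-(furan-3-yl)-1,3-dioxolan-2-yl]-2,6,10-trimethyldodeca-6,9-dien-1-ylidene]-4-(methoxymethoxy)-3-methylfuran-2(5H)-one | CC1=C(OCOC)/C(=C\[C@@H](C)CCC/C(C)=C/C/C=C(\C)CCC2(OCCO2)c2ccoc2)OC1=O | intermediate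
27 | (5E)-5-[(2S,6E,9E)-13-(furan-3-yl)-2,6,10-trimethyl-13-oxotrideca-6,9-dien-1-ylidene]-4-hydroxy-3-methylfuran-2(5H)-one | CC1=C(O)/C(=C\[C@@H](C)CCC/C(C)=C/C/C=C(\C)CCC(=O)c2ccoc2)OC1=O | target

**Step count and risks**

Total steps: 15. Longest linear sequence: 9 steps (8 → 9 → 10 → 13 → 14 → 15 → 22 → 23 → 26 → 27).

Steps most likely to fail:

1. Step 14. The unstabilised secondary carbanion may partly invert between exchange and zinc transfer. The furan may be lithiated next to the dioxolane. β-Hydride elimination and re-insertion at palladium may move the metal along the chain. Reversal of the vinyl-palladium species to an alkyne complex may erode the E geometry. Fallback (tin in place of zinc, no carbanion of the substrate): setting out from alcohol 22, mesylation (MsCl, Et3N, CH2Cl2, 0 °C) gives (2R,6E,9E)-12-[2-(furan-3-yl)-1,3-dioxolan-2-yl]-6,10-dimethyldodeca-6,9-dien-2-yl methanesulfonate F1. SN2 displacement with the lithium stannide made from 5-chloro-1-aza-5-stannabicyclo[3.3.3]undecane and lithium naphthalenide (THF, −78 °C → rt) should give, with inversion, the isolable and configurationally stable 5-[(2S,6E,9E)-12-[2-(furan-3-yl)-1,3-dioxolan-2-yl]-6,10-dimethyldodeca-6,9-dien-2-yl]-1-aza-5-stannabicyclo[3.3.3]undecane F2. Its stereoretentive Stille coupling with 7 (Pd(dba)2, JackiePhos, CuCl, KF, MeCN, 60 °C) comes back to the route at 26.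

2. Step 3. The lithium carboxylate aldehyde may precipitate or react too slowly as a vinylogous formate, and the β-alkoxy group may be lost by addition–elimination, so that homologation stalls. Fallback (homologation at the ester level under carbonate, not on a dianion): setting out from 4, O-methylation of the open-chain tautomer (TMSCHN2, MeOH/toluene, 0 °C) gives methyl (2E)-3-(methoxymethoxy)-2-methyl-4-oxobut-2-enoate F3. The Ohira–Bestmann variant of the Seyferth–Gilbert homologation (dimethyl (1-diazo-2-oxopropyl)phosphonate, K2CO3, MeOH, 0 °C) gives methyl (2E)-3-(methoxymethoxy)-2-methylpent-2-en-4-ynoate F4. Saponification (LiOH, THF/H2O, 0 °C → rt) comes back to the route at 6.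

3. Step 2. The alkoxide of the product may ring-open to the aldehyde and condense with unreacted furanolate, or the furanolate may add to the sulfonimine by-product. Fallback (oxidation of an isolated silyl dienol ether in place of the free enolate): setting out from 2, silylation (TBSOTf, Et3N, CH2Cl2, 0 °C) gives tert-butyl{[4-(methoxymethoxy)-3-methylfuran-2-yl]oxy}dimethylsilane F5. Oxidation of this 2-silyloxyfuran at C5 with dimethyldioxirane (acetone, −78 °C) and loss of silicon on aqueous work-up comes back to the route at 4.

Further compounds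
F1 | step 14 | (2R,6E,9E)-12-[2-(furan-3-yl)-1,3-dioxolan-2-yl]-6,10-dimethyldodeca-6,9-dien-2-yl methanesulfonate | C[C@@H](OS(C)(=O)=O)CCC/C(C)=C/C/C=C(\C)CCC1(OCCO1)c1ccoc1
F2 | step 14 | 5-[(2S,6E,9E)-12-[2-(furan-3-yl)-1,3-dioxolan-2-yl]-6,10-dimethyldodeca-6,9-dien-2-yl]-1-aza-5-stannabicyclo[3.3.3]undecane | C[C@H]([Sn]12CCCN(CCC1)CCC2)CCC/C(C)=C/C/C=C(\C)CCC1(OCCO1)c1ccoc1
F3 | step 3 | methyl (2E)-3-(methoxymethoxy)-2-methyl-4-oxobut-2-enoate | O=C/C(OCOC)=C(/C)C(=O)OC
F4 | step 3 | methyl (2E)-3-(methoxymethoxy)-2-methylpent-2-en-4-ynoate | C#C/C(OCOC)=C(/C)C(=O)OC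
F5 | step 2 | tert-butyl{[4-(methoxymethoxy)-3-methylfuran-2-yl]oxy}dimethylsilane | CC1=C(O[Si](C)(C)C(C)(C)C)OC=C1OCOC
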